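The data were generated by integration with made-up constants; noise was put on by code.

Each flask is closed and stirred at constant volume, so the reagent charged is the reagent it has to work with.

| flask | starting material | reagent | remark | time |
|---|---|---|---|---|
| Saturday's | 0.15 M | 0.12 M | run made earlier |  |
| Tuesday's | 0.050 M | 0.12 M | run made earlier |  |
| north-west | 0.10 M | 0.0300 M |  | 1.0 h |
| south-west | 0.10 M | 0.120 M |  | 1.0 h |
| north-east | 0.10 M | 0.0400 M |  | 1.0 h |
| south | 0.10 M | 0.0600 M |  | 1.0 h |

- Saturday's (time / min: single product / %): 3.00: 14; 5.00: 22; 10.0: 27; 20.0: 44; 40.0: 57
- Tuesday's (time / min: single product / %): 3.00: 17; 5.00: 24; 10.0: 27; 20.0: 40; 40.0: 58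

(standard deviation of a reading: 2 percentage points)



* all flasks from highest to lowest amount of single product, in percent of the starting material charged, at 1.0 h (north-west / south-west / north-east / south)
* the amount of single product, in percent of the starting material charged of the flask you put first, at 1.0 h
* the amount of single product, in percent of the starting material charged of the flask you put last, at 1.0 h

1. I assume that one reagent makes one single product. The rate of product formed over the rate of reagent lost is then one, time drops out, and product cannot pass the reagent charged.

2. First extreme: north-west runs fast and its reagent turns wholly into product. That gives 30.0 %, the reagent charged over the starting material charged, which I call the reagent ceiling. Reagent is then the limiting reagent.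

3. Second extreme: north-west never spends its reagent. Taking first order in reagent, its time 1.0 h at [reagent] = 0.0300 M counts like 15.0 min at 0.120 M, where the earlier readings lie near 34.5 %.

4. The ceiling is lower than that, and I expect north-west to fall short of both extremes, so I put it under 30.0 %.

5. South-west has a reagent ceiling of 120 %, which is more than its starting material allows, so starting material is the limiting one in south-west, and I expect that flask to run on past Tuesday's 58 % at 40.0 min. Its ceiling stands above the others. South follows with a ceiling of 60.0 % and north-east with 40.0 %, and I rank the flasks in that order, with north-west last.

6. The forecast gives south-west > south > north-east > north-west, with top 65 % (60 % to 71 %) and low 29 % (21 % to 37 %), assuming that “more reagent gives more product”. Its range for low reaches higher than my ceiling for north-west.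

7. The flasks give south-west > south > north-east > north-west, with top 71.6 % and low 25.2 %. The order agrees, and the top lies 6.6 percentage points above the forecast.

    reagent + single product ⇌ bis adduct + by-product (K = 0.320, k = 1.10 L mol⁻¹ min⁻¹)
    starting material + reagent → single product + by-product (k = 1.50 L mol⁻¹ min⁻¹)
    starting material ⇌ dormant form (K = 1.90, k = 0.850 min⁻¹)

8. North-west ends under its ceiling, at 84.0 % of it. A neighbouring flask, charged like north-west but with 0.0075 M of reagent, has a ceiling of 7.50 %. It gives 6.65 %, again under its ceiling, at 88.7 % of it. That neighbour ends with 4.9 % of its reagent unbound.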